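**Strategy.** The route rests on cutting ring D (C14–C15–C16–C18–O20), the α-methyl γ-lactone whose carbinol carbon C14 sits on the amino carbon C13, back to a C13 aldehyde. In one operation a zinc Barbier reaction with ethyl 2-(bromomethyl)acrylate forms C14–C15, sets C14 and, through attack of the zinc alkoxide on the ester, closes O20–C18 to the α-methylene lactone. The precursor is the tetracyclic aldehyde in which rings A (cyclopentane), B (lactone), C and E (half-twisted 1-azabicyclo[4.3.1]decan-10-one) are complete and O26 is silylated. It is built from (+)-Corey lactone diol by conjugate addition/acylation at C27, iridium-catalysed amination at C13, nosyl-amide ring closure and transannular lactamisation.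

Key step: step 18

**Remarks**
- Atom labels follow the order of the atoms in the target SMILES (C1, C2 ethyl; C3; C4; O5; C6(=O7); C8(C9); C10; C11; C12; C13; C14; C15; C16(C17); C18(=O19); O20; N21; C22–C24; C25(O26); C27; C28(=O29)).
- Rings: A = C3, C4, C10, C11, C27; B = C4, O5, C6, C8, C10; C = C11, C12, C13, N21, C28, C27; D = C14, C15, C16, C18, O20; E = N21, C22, C23, C24, C25, C27, C28.
- Assumption: (+)-Corey lactone diol 1, the enantiomer of the prostaglandin intermediate, is taken as commercially available.
- The acetal or hemiacetal carbon C6 in 3–9, 11 and 12 is an anomeric mixture that is erased in step 8; its centre is left open in the SMILES.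
- The sense of induction in step 14 is taken from the empirical model for iridium phosphoramidite catalysts; the ligand antipode is chosen accordingly.

## Route

**Step 1**
Reactants: 1 (+)-Corey lactone diol
Product: 2 iodo lactone (C12 iodide, C27 hydroxyl free)
Conditions: I2, PPh3, imidazole, THF, 0 °C
Reagents that add atoms: iodine, II
Why: Appel-type iodination converts the unhindered primary C12 hydroxyl much faster than the secondary C27 hydroxyl.

**Step 2**
Reactants: 2 iodo lactone
Product: 4 iodo methyl acetal, via lactol 3 (not isolated)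
Conditions: iBu2AlH, CH2Cl2, −78 °C; aq potassium sodium tartrate; then MeOH, PPTS (cat.), rt
Reagents that add atoms: methanol, CO
Why: Partial reduction of the γ-lactone followed by Fischer-type acetalisation masks ring B as a methyl acetal, so that O5 is no longer a carboxylate leaving group β to the C27 ketone enolate of step 5.

**Step 3**
Reactants: 4 iodo methyl acetal
Product: 5 allyl alcohol acetal (C11 allyl group)
Conditions: CH2=CHMgBr (4 equiv), CuI (20 mol%), THF, −30 → 0 °C
Reagents that add atoms: vinylmagnesium bromide, C=C[Mg]Br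
Why: Copper-catalysed sp3–sp2 cross-coupling of the primary iodide with the vinyl Grignard reagent turns C12 into an allyl group, one extra equivalent being consumed by the free C27 hydroxyl.

**Step 4**
Reactants: 5 allyl alcohol acetal
Product: 6 C27 ketone
Conditions: Dess–Martin periodinane, CH2Cl2, rt
Reagents that add atoms: none
Why: Dess–Martin oxidation of the secondary alcohol proceeds under neutral conditions that leave the acetal, the alkene and the C11 centre untouched.

**Step 5**
Reactants: 6 C27 ketone
Product: 8 enol triflate (C27=C3), via potassium enolate 7 (not isolated)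
Conditions: KN(SiMe3)2, THF, −78 °C; then N-(5-chloropyridin-2-yl)triflimide, −78 °C; aq NH4Cl
Reagents that add atoms: N-(5-chloropyridin-2-yl)bis(trifluoromethanesulfonyl)imide, FC(F)(F)S(=O)(=O)N(c1ccc(Cl)cn1)S(=O)(=O)C(F)(F)F
Why: Kinetic deprotonation takes the C3 methylene rather than the allyl-bearing C11 methine, and O-triflation at −78 °C traps the enolate before the poor alkoxide leaving group O5 can be expelled.

**Step 6**
Reactants: 8 enol triflate
Product: 9 cyclopentene methyl ester (C28 on C27, C27=C3)
Conditions: Pd(OAc)2 (5 mol%), 1,3-bis(diphenylphosphino)propane, CO (1 atm), MeOH, Et3N, DMF, 50 °C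
Reagents that add atoms: carbon monoxide, [C-]#[O+]; methanol, CO
Why: Palladium-catalysed methoxycarbonylation of the vinyl triflate installs C28, methanolysis of the acyl-palladium species outrunning insertion of the remote allyl group.

**Step 7**
Reactants: 9 cyclopentene methyl ester; 10 4-chlorobutanoyl chloride
Product: 12 β-keto ester acetal (C27 quaternary), via lithium ester enolate 11 (not isolated)
Conditions: Et2CuLi (from EtLi and CuI), Et2O, −78 → −30 °C; then 10, THF, −78 → 0 °C; aq NH4Cl
Reagents that add atoms: lithium diethylcuprate, [Li+].CC[Cu-]CC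
Why: In a tandem cuprate conjugate addition and enolate C-acylation, ethyl adds to C3 on the convex face anti to the allylic O5, and the enolate is acylated at C27 anti to both the new ethyl group and the C11 allyl group, which places C28 cis to C12 and C25 trans to it.

**Step 8**
Reactants: 12 β-keto ester acetal
Product: 13 keto ester lactone (ring B restored)
Conditions: CrO3, H2SO4, acetone/H2O, 0 °C
Reagents that add atoms: water, O
Why: Jones oxidation hydrolyses the methyl acetal and oxidises the lactol in one pot without affecting the ketone, the ester, the chloride or the terminal alkene.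

**Step 9**
Reactants: 13 keto ester lactone
Product: 14 (25R)-alcohol
Conditions: (S)-2-methyl-CBS-oxazaborolidine (20 mol%), catecholborane, toluene, −78 → −20 °C
Reagents that add atoms: none
Why: The oxazaborolidine-catalysed (CBS) reduction distinguishes the quaternary C27 (large) from the C24 methylene (small) and sets (25R) under reagent control, while catecholborane leaves the alkene, the ester and the lactone alone.

**Step 10**
Reactants: 14 (25R)-alcohol
Product: 15 TBS ether
Conditions: TBSOTf, 2,6-lutidine, CH2Cl2, 0 °C
Reagents that add atoms: tert-butyldimethylsilyl triflate, CC(C)(C)[Si](C)(C)OS(=O)(=O)C(F)(F)F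
Why: Silyl triflate silylation protects the hindered neopentyl-type secondary hydroxyl O26 as the ether that is carried to the last step.

**Step 11**
Reactants: 15 TBS ether
Product: 17 8-epi methyl lactone (C9 mainly on the convex face), via lithium lactone enolate 16 (not isolated)
Conditions: LiN(iPr)2, THF, −78 °C; then MeI, −78 → −40 °C
Reagents that add atoms: iodomethane, CI
Why: Enolate alkylation at C8, the only enolisable position, brings in C9, and the configuration formed here does not matter because step 12 resets it.

**Step 12**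
Reactants: 17 8-epi methyl lactone
Product: 19 (8S)-methyl lactone, via lithium methyl-lactone enolate 18 (not isolated)
Conditions: LiN(iPr)2, THF, −78 → −40 °C; then 2,6-di-tert-butyl-4-methylphenol, THF, −78 °C
Reagents that add atoms: none
Why: Kinetic protonation of the planar enolate by a hindered phenol from the convex face of the cis-fused bicycle puts H8 syn to H10 and leaves C9 on the concave face, cis to C11, as in the target.

**Step 13**
Reactants: 19 (8S)-methyl lactone; 20 allyl methyl carbonate
Product: 21 (E)-allylic methyl carbonate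
Conditions: second-generation Grubbs catalyst (5 mol%), 20 (5 equiv), CH2Cl2, 40 °C
Reagents that add atoms: none
Why: Olefin cross-metathesis of the terminal allyl group with the allyl carbonate gives the linear (E)-allylic carbonate needed for branched-selective amination.

**Step 14**
Reactants: 21 (E)-allylic methyl carbonate; 22 2-nitrobenzenesulfonamide
Product: 23 (13R)-N-nosyl allylic amine
Conditions: [Ir(cod)Cl]2 (2 mol%), binaphthol-derived bis(1-phenylethyl)amine phosphoramidite (4 mol%, antipode that gives 13R), 1,5,7-triazabicyclo[4.4.0]dec-5-ene (10 mol%), THF, 50 °C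
Reagents that add atoms: none
Why: Iridium-catalysed asymmetric allylic amination with the nosyl amide as ammonia equivalent attacks the substituted allyl terminus and sets (13R) under catalyst control, the terminal vinyl group serving as the masked C14 aldehyde.

**Step 15**
Reactants: 23 (13R)-N-nosyl allylic amine
Product: 24 N-nosyl azonane (N21–C22 closed)
Conditions: Cs2CO3, n-Bu4NI (20 mol%), MeCN (0.003 M), 70 °C
Reagents that add atoms: none
Why: Intramolecular N-alkylation of the acidic 2-nitrobenzenesulfonamide by the primary chloride, activated by iodide exchange, is the standard way to close eight- to ten-membered cyclic amines and here forms the nine-membered ring under high dilution.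

**Step 16**
Reactants: 24 N-nosyl azonane
Product: 26 vinyl twisted lactam (rings A, B, C, E), via azonane amino ester 25 (not isolated)
Conditions: PhSH, K2CO3, DMF, rt; then 70 °C
Reagents that add atoms: none
Why: Thiolate ipso-substitution removes the nosyl group, and the freed N21, held across the nine-membered ring from the C28 ester, acylates transannularly, which is the known way to one-carbon-bridged 1-azabicyclo[4.3.1]decan-10-ones and avoids N-alkylation of a planar lactam.

**Step 17**
Reactants: 26 vinyl twisted lactam
Product: 28 C13 aldehyde, via vicinal diol 27 (not isolated)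
Conditions: OsO4 (2 mol%), NaIO4, 2,6-lutidine, dioxane/H2O, rt
Reagents that add atoms: osmium tetroxide, O=[Os](=O)(=O)=O; sodium periodate, [Na+].[O-]I(=O)(=O)=O
Why: Dihydroxylation–periodate cleavage (Lemieux–Johnson) of the vinyl group releases the C14 aldehyde under near-neutral, non-reducing conditions, so that lactone B and the ketone-like C28 carbonyl are untouched and C13 is not epimerised.

**Step 18**
Reactants: 28 C13 aldehyde; 29 ethyl 2-(bromomethyl)acrylate
Product: 32 α-methylene lactone (ring D closed), via allylzinc bromide 30 (not isolated), via zinc alkoxide 31 (not isolated)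
Conditions: 29, activated Zn dust, THF, 0 °C; then 28, ZnBr2 (1 equiv), THF, −40 °C → rt; aq NH4Cl
Reagents that add atoms: none
Why: Zinc inserts into the allylic C–Br bond of 29, the 2-(ethoxycarbonyl)allylzinc bromide adds through its γ-carbon to the aldehyde in a six-membered chair transition state (C14–C15), and the zinc alkoxide then attacks the ethyl ester and expels ethoxide (O20–C18). The closest precedent is the Barbier/Reformatsky-type synthesis of α-methylene γ-butyrolactones from 2-(bromomethyl)acrylates and aldehydes, N-acyl α-amino aldehydes included. Ring D closes by 5-exo-trig acyl substitution of the homoallylic alkoxide on the ester carbonyl. C14 is controlled by the C13 centre: divalent zinc bridges the aldehyde oxygen and the pyramidal bridgehead N21 (or O29) of the half-twisted lactam, and the allyl group enters this chelate from the side of H13, away from C12, to give the threo (13R,14R) isomer. The step needs this chelation-controlled diastereoselectivity and chemoselectivity for the aldehyde; the first is secured by the partly free lone pair on N21 and the added ZnBr2, the second by the low reactivity of the allylzinc towards lactone B and the shielded C28 carbonyl. C13 is preserved because the aldehyde is made under neutral conditions and consumed at low temperature.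

**Step 19**
Reactants: 32 α-methylene lactone
Product: 33 O26-TBS ether of the target
Conditions: H2 (1 atm), Pd/C (10 wt%), EtOAc, rt
Reagents that add atoms: none
Why: Heterogeneous hydrogenation delivers hydrogen to the exocyclic methylene of ring D from the face away from the C13 substituent on C14, which gives the cis 14,16 relationship (16R).

**Step 20**
Reactants: 33 O26-TBS ether of the target
Product: 34 target
Conditions: HF·pyridine, pyridine, THF, 0 °C → rt
Reagents that add atoms: none
Why: Buffered fluoride desilylation frees O26 without opening either lactone or the twisted lactam.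

## Compound list

1 | (+)-Corey lactone diol, (3aS,4R,5S,6aR)-5-hydroxy-4-(hydroxymethyl)hexahydro-2H-cyclopenta[b]furan-2-one | C1[C@H]2OC(=O)C[C@H]2[C@H](CO)[C@H]1O | starting material
2 | iodo lactone, 1 with the C12 hydroxyl replaced by iodine | C1[C@H]2OC(=O)C[C@H]2[C@H](CI)[C@H]1O | intermediate
3 | lactol of 2 (C6 hemiacetal, formed in the flask) | C1[C@H]2OC(O)C[C@H]2[C@H](CI)[C@H]1O | intermediate
4 | iodo methyl acetal, 4-(iodomethyl)-2-methoxyhexahydro-2H-cyclopenta[b]furan-5-ol, ring centres as in 1 | C1[C@H]2OC(OC)C[C@H]2[C@H](CI)[C@H]1O | intermediate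
5 | allyl alcohol acetal, 4-allyl-2-methoxyhexahydro-2H-cyclopenta[b]furan-5-ol, ring centres as in 1 | C1[C@H]2OC(OC)C[C@H]2[C@H](CC=C)[C@H]1O | intermediate
6 | C27 ketone, 4-allyl-2-methoxyhexahydro-2H-cyclopenta[b]furan-5-one | C1[C@H]2OC(OC)C[C@H]2[C@H](CC=C)C1=O | intermediate
7 | potassium enolate of 6 towards C3 (formed in the flask) | C=1[C@H]2OC(OC)C[C@H]2[C@H](CC=C)C=1O[K] | intermediate
8 | enol triflate of 6 (C27=C3) | C=1[C@H]2OC(OC)C[C@H]2[C@H](CC=C)C=1OS(=O)(=O)C(F)(F)F | intermediate
9 | methyl 4-allyl-2-methoxy-3,3a,4,6a-tetrahydro-2H-cyclopenta[b]furan-5-carboxylate (C27=C3 enoate) | C=1[C@H]2OC(OC)C[C@H]2[C@H](CC=C)C=1C(=O)OC | intermediate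
10 | 4-chlorobutanoyl chloride | ClCCCC(Cl)=O | starting material
11 | lithium ester enolate after ethyl addition to C3 (ethyl trans to O5, formed in the flask) | CC[C@@H]1[C@H]2OC(OC)C[C@H]2[C@H](CC=C)C1=C(OC)O[Li] | intermediate
12 | β-keto ester acetal, methyl 4-allyl-5-(4-chlorobutanoyl)-6-ethyl-2-methoxyhexahydro-2H-cyclopenta[b]furan-5-carboxylate, ester cis to ethyl and allyl | CC[C@@H]1[C@H]2OC(OC)C[C@H]2[C@H](CC=C)[C@@]1(C(=O)OC)C(=O)CCCCl | intermediate
13 | keto ester lactone, the 2-oxo analogue of 12 | CC[C@@H]1[C@H]2OC(=O)C[C@H]2[C@H](CC=C)[C@@]1(C(=O)OC)C(=O)CCCCl | intermediate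
14 | (25R)-alcohol, 13 with the C25 ketone reduced | CC[C@@H]1[C@H]2OC(=O)C[C@H]2[C@H](CC=C)[C@@]1(C(=O)OC)[C@H](O)CCCCl | intermediate
15 | TBS ether of 14 at O26 | CC[C@@H]1[C@H]2OC(=O)C[C@H]2[C@H](CC=C)[C@@]1(C(=O)OC)[C@H](O[Si](C)(C)C(C)(C)C)CCCCl | intermediate
16 | lithium enolate of lactone B in 15 (formed in the flask) | CC[C@@H]1[C@H]2OC(O[Li])=C[C@H]2[C@H](CC=C)[C@@]1(C(=O)OC)[C@H](O[Si](C)(C)C(C)(C)C)CCCCl | intermediate
17 | 8-epi methyl lactone (8R, C9 on the convex face, major epimer) | CC[C@@H]1[C@H]2OC(=O)[C@H](C)[C@H]2[C@H](CC=C)[C@@]1(C(=O)OC)[C@H](O[Si](C)(C)C(C)(C)C)CCCCl | intermediate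
18 | lithium enolate of the C8-methyl lactone (formed in the flask) | CC[C@@H]1[C@H]2OC(O[Li])=C(C)[C@H]2[C@H](CC=C)[C@@]1(C(=O)OC)[C@H](O[Si](C)(C)C(C)(C)C)CCCCl | intermediate
19 | (8S)-methyl lactone (C9 on the concave face, cis to C11) | CC[C@@H]1[C@H]2OC(=O)[C@@H](C)[C@H]2[C@H](CC=C)[C@@]1(C(=O)OC)[C@H](O[Si](C)(C)C(C)(C)C)CCCCl | intermediate
20 | allyl methyl carbonate | C=CCOC(=O)OC | starting material
21 | (E)-allylic methyl carbonate, 19 with the allyl terminus extended to CH=CH–CH2OCO2Me | CC[C@@H]1[C@H]2OC(=O)[C@@H](C)[C@H]2[C@H](C/C=C/COC(=O)OC)[C@@]1(C(=O)OC)[C@H](O[Si](C)(C)C(C)(C)C)CCCCl | intermediate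
22 | 2-nitrobenzenesulfonamide | NS(=O)(=O)c1ccccc1[N+](=O)[O-] | starting material
23 | (13R)-N-(2-nitrophenylsulfonyl) allylic amine (C13 bears NH-nosyl and vinyl) | CC[C@@H]1[C@H]2OC(=O)[C@@H](C)[C@H]2[C@H](C[C@H](C=C)NS(=O)(=O)c3ccccc3[N+](=O)[O-])[C@@]1(C(=O)OC)[C@H](O[Si](C)(C)C(C)(C)C)CCCCl | intermediate
24 | N-nosyl azonane (nine-membered ring N21, C13, C12, C11, C27, C25, C24, C23, C22) | CC[C@@H]1[C@H]2OC(=O)[C@@H](C)[C@H]2[C@@H]2C[C@H](C=C)N(S(=O)(=O)c3ccccc3[N+](=O)[O-])CCC[C@@H](O[Si](C)(C)C(C)(C)C)[C@@]12C(=O)OC | intermediate
25 | azonane amino ester, 24 without the nosyl group (formed in the flask) | CC[C@@H]1[C@H]2OC(=O)[C@@H](C)[C@H]2[C@@H]2C[C@H](C=C)NCCC[C@@H](O[Si](C)(C)C(C)(C)C)[C@@]12C(=O)OC | intermediate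
26 | vinyl twisted lactam (N21–C28 closed, C13 vinyl) | CC[C@@H]1[C@H]2OC(=O)[C@@H](C)[C@H]2[C@@H]2C[C@H](C=C)N3CCC[C@@H](O[Si](C)(C)C(C)(C)C)[C@@]12C3=O | intermediate
27 | vicinal diol from the vinyl group of 26 (formed in the flask, carbinol centre open) | CC[C@@H]1[C@H]2OC(=O)[C@@H](C)[C@H]2[C@@H]2C[C@H](C(O)CO)N3CCC[C@@H](O[Si](C)(C)C(C)(C)C)[C@@]12C3=O | intermediate
28 | C13 aldehyde of the tetracyclic twisted lactam, O26 TBS ether (13R) | CC[C@@H]1[C@H]2OC(=O)[C@@H](C)[C@H]2[C@@H]2C[C@H](C=O)N3CCC[C@@H](O[Si](C)(C)C(C)(C)C)[C@@]12C3=O | intermediate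
29 | ethyl 2-(bromomethyl)acrylate | C=C(CBr)C(=O)OCC | starting material
30 | [2-(ethoxycarbonyl)allyl]zinc bromide (formed in the flask) | C=C(C[Zn]Br)C(=O)OCC | intermediate
31 | zinc alkoxide of the (14R) γ-hydroxy α-methylene ester (formed in the flask) | CC[C@@H]1[C@H]2OC(=O)[C@@H](C)[C@H]2[C@@H]2C[C@H]([C@@H](CC(=C)C(=O)OCC)O[Zn]Br)N3CCC[C@@H](O[Si](C)(C)C(C)(C)C)[C@@]12C3=O | intermediate
32 | α-methylene lactone at C13 (13R,14R), O26 TBS ether | CC[C@@H]1[C@H]2OC(=O)[C@@H](C)[C@H]2[C@@H]2C[C@H]([C@H]3CC(=C)C(=O)O3)N3CCC[C@@H](O[Si](C)(C)C(C)(C)C)[C@@]12C3=O | intermediate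
33 | O26-TBS ether of the target (14R,16R cis lactone D) | CC[C@@H]1[C@H]2OC(=O)[C@@H](C)[C@H]2[C@@H]2C[C@H]([C@H]3C[C@@H](C)C(=O)O3)N3CCC[C@@H](O[Si](C)(C)C(C)(C)C)[C@@]12C3=O | intermediate
34 | CNP0120800.1 | CC[C@@H]1[C@H]2OC(=O)[C@@H](C)[C@H]2[C@@H]2C[C@H]([C@H]3C[C@@H](C)C(=O)O3)N3CCC[C@@H](O)[C@@]12C3=O | target

## Step count and risks

Total step count: 20. Longest linear sequence: 20 steps (1 → 34). The aldehyde 28 is reached in 17 steps.

Steps most likely to fail:

**Step 18.** The risk is poor facial selectivity at the aldehyde: if zinc chelation to N21 is weak, Felkin-type addition gives the 14-epimer, and enolisation could erode C13. The fallback sets out from aldehyde 28 and replaces substrate control by reagent control. Allylboration with an enantiopure 2-(ethoxycarbonyl)allylboronate carrying a camphor-derived diol, catalysed by Sc(OTf)3 in CH2Cl2 at −78 °C, proceeds through a closed chair transition state that overrides the substrate bias and gives the open-chain (14R) γ-hydroxy α-methylene ester F1. Lactonisation with PPTS in toluene then comes back to the route at 32.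

**Step 7.** The risk is sluggish addition of the cuprate to the trisubstituted enoate, or O-acylation or protonation of the copper-bound enolate by the enolisable acid chloride. The fallback sets out from enoate 9 and separates the two bond formations. EtMgBr with CuBr·SMe2 (cat.) and TMSCl in THF at −78 °C gives the silyl ketene acetal F2. MeLi regenerates lithium enolate 11, which is added to 4-chlorobutanal in the presence of ZnCl2 to give the β-hydroxy ester F3 as a C25 epimer mixture. Dess–Martin oxidation comes back to the route at 12.

**Step 15.** The risk is that intermolecular alkylation (oligomers) and E2 loss of HCl outrun closure of the nine-membered ring. The fallback sets out from carbonate 21 and closes the ring at the other nitrogen bond. Intermolecular alkylation of excess 2-nitrobenzenesulfonamide 22 by the primary chloride (NaI, Cs2CO3, DMF, 60 °C) gives the C22 sulfonamide carbonate F4. Intramolecular iridium-catalysed allylic amination under dilution, with the same catalyst as in step 14, then forms N21–C13, sets (13R) and comes back to the route at 24.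

## Further compounds

F1 | step 18 | (13R,14R) open-chain γ-hydroxy α-methylene ethyl ester of the tetracycle, O26 TBS ether | CC[C@@H]1[C@H]2OC(=O)[C@@H](C)[C@H]2[C@@H]2C[C@H]([C@H](O)CC(=C)C(=O)OCC)N3CCC[C@@H](O[Si](C)(C)C(C)(C)C)[C@@]12C3=O
F2 | step 7 | trimethylsilyl ketene acetal of the 3-ethyl ester (ethyl trans to O5) | CC[C@@H]1[C@H]2OC(OC)C[C@H]2[C@H](CC=C)C1=C(OC)O[Si](C)(C)C
F3 | step 7 | β-hydroxy ester acetal, C25 carbinol epimers | CC[C@@H]1[C@H]2OC(OC)C[C@H]2[C@H](CC=C)[C@@]1(C(=O)OC)C(O)CCCCl
F4 | step 15 | C22 N-nosyl amine bearing the (E)-allylic methyl carbonate | CC[C@@H]1[C@H]2OC(=O)[C@@H](C)[C@H]2[C@H](C/C=C/COC(=O)OC)[C@@]1(C(=O)OC)[C@H](O[Si](C)(C)C(C)(C)C)CCCNS(=O)(=O)c3ccccc3[N+](=O)[O-]
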